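**Strategy.** Ring B is built, not brominated. Its substituents in sequence (C1' CH2 bridge, C2'–Br, C3'–Br, C4'–OH, C5'–OH, C6'–H) map C3', C2', C1', C6' onto C3–C6 of a 2-pyrone and C4'/C5' onto an oxygenated alkene. Heating a 3,4-dibromo-5-benzyl-2-pyrone that carries fully silylated ring A with tris(trimethylsilyloxy)ethene forms C3'–C4' and C5'–C6' by [4+2] cycloaddition. Loss of CO2 and Me3SiOH then delivers aromatic ring B as its bis-silyl catechol ether in one operation. The pyrone comes from methyl 4-O-methylgallate and tert-butyl acetoacetate, and fluoride releases the target.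

Key step: step 11

Remark on the chemistry: the target has no stereocentre and no stereogenic double bond, so it is achiral and no stereocontrol is needed; the sp3 centres formed transiently in step 11 are lost on aromatisation. TBS = tert-butyldimethylsilyl, TMS = trimethylsilyl.

**Step 1**
Reactants: 1 methyl 3,5-dihydroxy-4-methoxybenzoate
Product: 3 methyl 2-formyl-3,5-dihydroxy-4-methoxybenzoate, via N-{[2,4-dihydroxy-3-methoxy-6-(methoxycarbonyl)phenyl]methylidene}-N-methylmethanaminium chloride 2 (not isolated)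
Conditions: POCl3, DMF, MeCN, 0 → 50 °C; then H2O, 50 °C
Reagents that add atoms: N,N-dimethylformamide CN(C)C=O; water O; phosphoryl chloride O=P(Cl)(Cl)Cl (chloride of 2 only)
Why: Vilsmeier–Haack formylation: C2 (equivalent to C6) is the only free position and is ortho to one hydroxyl and para to the other, the iminium group of 2 deactivates the ring against a second attack, and aqueous hydrolysis of 2 gives the aldehyde.

**Step 2**
Reactants: 3 methyl 2-formyl-3,5-dihydroxy-4-methoxybenzoate
Product: 4 methyl 3,5-bis(tert-butyldimethylsilyloxy)-2-formyl-4-methoxybenzoate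
Conditions: TBSCl (2.5 equiv), imidazole, DMF, rt
Reagents that add atoms: tert-butyldimethylsilyl chloride CC(C)(C)[Si](C)(C)Cl
Why: Silyl ether formation on both phenols with TBSCl/imidazole removes the acidic protons before the hydride and enolate steps and gives groups that fluoride will remove at the end.

**Step 3**
Reactants: 4 methyl 3,5-bis(tert-butyldimethylsilyloxy)-2-formyl-4-methoxybenzoate
Product: 5 [2,4-bis(tert-butyldimethylsilyloxy)-6-(hydroxymethyl)-3-methoxyphenyl]methanol
Conditions: DIBAL-H (5 equiv), CH2Cl2, −78 → 0 °C; Rochelle salt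
Reagents that add atoms: none
Why: Hydride reduction (DIBAL-H) of the aldehyde and the ester to the two benzylic alcohols; aryl silyl ethers are inert to DIBAL-H and aluminium alkoxides do not promote silyl migration from the neighbouring phenol oxygen.

**Step 4**
Reactants: 5 [2,4-bis(tert-butyldimethylsilyloxy)-6-(hydroxymethyl)-3-methoxyphenyl]methanol
Product: 6 {2,4-bis(tert-butyldimethylsilyloxy)-6-[(tert-butyldimethylsilyloxy)methyl]-3-methoxyphenyl}methanol
Conditions: TBSCl (1.05 equiv), imidazole, CH2Cl2, −30 → 0 °C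
Reagents that add atoms: tert-butyldimethylsilyl chloride CC(C)(C)[Si](C)(C)Cl
Why: Sterically controlled monosilylation: the hydroxymethyl group next to the ring C–H should react with the bulky silyl chloride much faster than the one flanked by the C2 silyl ether and the other CH2OH, leaving the future bridge carbon as the free alcohol.

**Step 5**
Reactants: 6 {2,4-bis(tert-butyldimethylsilyloxy)-6-[(tert-butyldimethylsilyloxy)methyl]-3-methoxyphenyl}methanol
Product: 7 2,4-bis(tert-butyldimethylsilyloxy)-6-[(tert-butyldimethylsilyloxy)methyl]-3-methoxybenzyl bromide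
Conditions: CBr4, PPh3, CH2Cl2, 0 °C; used at once without chromatography
Reagents that add atoms: carbon tetrabromide BrC(Br)(Br)Br
Why: Appel reaction: neutral SN2 bromination of the remaining primary benzylic alcohol via its alkoxyphosphonium salt, which the silyl ethers tolerate at 0 °C.

**Step 6**
Reactants: 7 2,4-bis(tert-butyldimethylsilyloxy)-6-[(tert-butyldimethylsilyloxy)methyl]-3-methoxybenzyl bromide; 8 tert-butyl acetoacetate
Product: 9 tert-butyl 5-{2,4-bis(tert-butyldimethylsilyloxy)-6-[(tert-butyldimethylsilyloxy)methyl]-3-methoxyphenyl}-3-oxopentanoate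
Conditions: 8 (1.5 equiv), LDA (2 equiv per 8), THF, 0 °C; then 7, −78 → 0 °C; AcOH
Reagents that add atoms: none
Why: γ-Alkylation of a β-keto ester dianion: the terminal carbanion, the more basic and more nucleophilic site, is benzylated by the reactive bromide, and this bond becomes the link between the bridge CH2 and pyrone C5.

**Step 7**
Reactants: 9 tert-butyl 5-{2,4-bis(tert-butyldimethylsilyloxy)-6-[(tert-butyldimethylsilyloxy)methyl]-3-methoxyphenyl}-3-oxopentanoate
Product: 11 5-{2,4-bis(tert-butyldimethylsilyloxy)-6-[(tert-butyldimethylsilyloxy)methyl]-3-methoxybenzyl}-4-hydroxy-2H-pyran-2-one, via tert-butyl (4Z)-5-{2,4-bis(tert-butyldimethylsilyloxy)-6-[(tert-butyldimethylsilyloxy)methyl]-3-methoxyphenyl}-4-(hydroxymethylidene)-3-oxopentanoate 10 (not isolated)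
Conditions: LDA (2.1 equiv), THF, −78 → −20 °C; HCO2Me, −78 → 0 °C; AcOH; then PhMe, 110 °C
Reagents that add atoms: methyl formate COC=O
Why: Claisen-type γ-formylation of the regenerated β-keto ester dianion gives the enolised 4-formyl ester 10, and on heating the tert-butyl β-keto ester loses tert-butanol (acylketene) and is captured by the enol oxygen, a neutral lactonisation to the 4-hydroxy-2-pyrone that spares the aryl silyl ethers.

**Step 8**
Reactants: 11 5-{2,4-bis(tert-butyldimethylsilyloxy)-6-[(tert-butyldimethylsilyloxy)methyl]-3-methoxybenzyl}-4-hydroxy-2H-pyran-2-one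
Product: 12 3-bromo-5-{2,4-bis(tert-butyldimethylsilyloxy)-6-[(tert-butyldimethylsilyloxy)methyl]-3-methoxybenzyl}-4-hydroxy-2H-pyran-2-one
Conditions: NBS (1.0 equiv), CH2Cl2, −20 → 0 °C
Reagents that add atoms: N-bromosuccinimide O=C1CCC(=O)N1Br
Why: Electrophilic bromination of the vinylogous-acid enol at C3, its only nucleophilic carbon (C5 is substituted), which should be far faster than aromatic substitution at the one C–H of silylated ring A when one equivalent of NBS is used cold.

**Step 9**
Reactants: 12 3-bromo-5-{2,4-bis(tert-butyldimethylsilyloxy)-6-[(tert-butyldimethylsilyloxy)methyl]-3-methoxybenzyl}-4-hydroxy-2H-pyran-2-one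
Product: 13 3-bromo-5-{2,4-bis(tert-butyldimethylsilyloxy)-6-[(tert-butyldimethylsilyloxy)methyl]-3-methoxybenzyl}-2-oxo-2H-pyran-4-yl trifluoromethanesulfonate
Conditions: Tf2O (1.1 equiv), Et3N, CH2Cl2, −78 °C
Reagents that add atoms: trifluoromethanesulfonic anhydride O=S(=O)(OS(=O)(=O)C(F)(F)F)C(F)(F)F
Why: O-Sulfonylation of the acidic 4-hydroxyl (enol triflate formation) turns C4 into a vinylogous acyl triflate.

**Step 10**
Reactants: 13 3-bromo-5-{2,4-bis(tert-butyldimethylsilyloxy)-6-[(tert-butyldimethylsilyloxy)methyl]-3-methoxybenzyl}-2-oxo-2H-pyran-4-yl trifluoromethanesulfonate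
Product: 14 3,4-dibromo-5-{2,4-bis(tert-butyldimethylsilyloxy)-6-[(tert-butyldimethylsilyloxy)methyl]-3-methoxybenzyl}-2H-pyran-2-one
Conditions: LiBr (3 equiv), acetone, rt
Reagents that add atoms: lithium bromide [Li+].[Br-]
Why: Nucleophilic vinylic substitution (addition–elimination) of bromide at C4, β to the lactone carbonyl, with triflate as the far better leaving group so that the exchange runs one way; the second bromine is thus placed without any arene bromination.

**Step 11**
Reactants: 14 3,4-dibromo-5-{2,4-bis(tert-butyldimethylsilyloxy)-6-[(tert-butyldimethylsilyloxy)methyl]-3-methoxybenzyl}-2H-pyran-2-one; 15 tris(trimethylsilyloxy)ethene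
Product: 18 3,4-dibromo-5-{2,4-bis(tert-butyldimethylsilyloxy)-6-[(tert-butyldimethylsilyloxy)methyl]-3-methoxybenzyl}-1,2-bis(trimethylsilyloxy)benzene, via 4,5-dibromo-6-{2,4-bis(tert-butyldimethylsilyloxy)-6-[(tert-butyldimethylsilyloxy)methyl]-3-methoxybenzyl}-7,8,8-tris(trimethylsilyloxy)-2-oxabicyclo[2.2.2]oct-5-en-3-one 16 (not isolated), via 1,2-dibromo-3-{2,4-bis(tert-butyldimethylsilyloxy)-6-[(tert-butyldimethylsilyloxy)methyl]-3-methoxybenzyl}-5,6,6-tris(trimethylsilyloxy)cyclohexa-1,3-diene 17 (not isolated)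
Conditions: 15 (4 equiv), PhMe, 120 °C, sealed tube, Ar; volatiles removed, crude carried on
Reagents that add atoms: none
Why: Inverse-electron-demand Diels–Alder reaction: the electron-poor dibromopyrone diene (C3=C4–C5=C6) and the trioxygenated alkene combine in an asynchronous [4+2], the nucleophilic CH(OTMS) carbon bonding to the unsubstituted C6 and the C(OTMS)2 carbon to C3, to give bridged lactone 16. Retro-[4+2] loss of CO2 gives cyclohexadiene 17, and 1,2-elimination of Me3SiOH (H from C5', one silyloxy group from C4') aromatises it to 18. The closest known reaction type is the aryl annulation of electron-poor (3-carbomethoxy- or halo-substituted) 2-pyrones with ketene acetals and 1,1,2-trialkoxyethenes, which likewise ends with loss of CO2 and an alcohol. Ring B is closed by the intermolecular [4+2] cycloaddition itself, which forms C3'–C4' and C5'–C6' in one event. No stereocentre has to be controlled, since the sp3 centres of 16 and 17 are destroyed and both orientations of the alkene converge on 18 (each new ring carbon keeps one silyloxy group). The selectivity needed is cycloaddition across C3/C6 over addition–elimination at C4–Br; it should be secured by neutral, base- and Lewis-acid-free thermal conditions and by the substrate, in which C6 is the only unsubstituted electrophilic terminus while C4 is flanked by C3–Br and the C5 benzyl group.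

**Step 12**
Reactants: 18 3,4-dibromo-5-{2,4-bis(tert-butyldimethylsilyloxy)-6-[(tert-butyldimethylsilyloxy)methyl]-3-methoxybenzyl}-1,2-bis(trimethylsilyloxy)benzene
Product: 19 4-(2,3-dibromo-4,5-dihydroxybenzyl)-5-(hydroxymethyl)-2-methoxybenzene-1,3-diol
Conditions: TBAF (6 equiv), AcOH (6 equiv), THF, 0 °C → rt, degassed, Ar
Reagents that add atoms: none
Why: Fluoride-mediated desilylation of all five Si–O bonds (three TBS, two TMS), buffered with acetic acid and run under argon so that the catechol is never exposed as its air-sensitive phenoxide.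

**Compound list**

1 | methyl 3,5-dihydroxy-4-methoxybenzoate | COC(=O)c1cc(O)c(OC)c(O)c1 | starting material
2 | N-{[2,4-dihydroxy-3-methoxy-6-(methoxycarbonyl)phenyl]methylidene}-N-methylmethanaminium chloride | COC(=O)c1cc(O)c(OC)c(O)c1C=[N+](C)C.[Cl-] | intermediate
3 | methyl 2-formyl-3,5-dihydroxy-4-methoxybenzoate | COC(=O)c1cc(O)c(OC)c(O)c1C=O | intermediate
4 | methyl 3,5-bis(tert-butyldimethylsilyloxy)-2-formyl-4-methoxybenzoate | COC(=O)c1cc(O[Si](C)(C)C(C)(C)C)c(OC)c(O[Si](C)(C)C(C)(C)C)c1C=O | intermediate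
5 | [2,4-bis(tert-butyldimethylsilyloxy)-6-(hydroxymethyl)-3-methoxyphenyl]methanol | OCc1cc(O[Si](C)(C)C(C)(C)C)c(OC)c(O[Si](C)(C)C(C)(C)C)c1CO | intermediate
6 | {2,4-bis(tert-butyldimethylsilyloxy)-6-[(tert-butyldimethylsilyloxy)methyl]-3-methoxyphenyl}methanol | OCc1c(CO[Si](C)(C)C(C)(C)C)cc(O[Si](C)(C)C(C)(C)C)c(OC)c1O[Si](C)(C)C(C)(C)C | intermediate
7 | 2,4-bis(tert-butyldimethylsilyloxy)-6-[(tert-butyldimethylsilyloxy)methyl]-3-methoxybenzyl bromide | BrCc1c(CO[Si](C)(C)C(C)(C)C)cc(O[Si](C)(C)C(C)(C)C)c(OC)c1O[Si](C)(C)C(C)(C)C | intermediate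
8 | tert-butyl acetoacetate (tert-butyl 3-oxobutanoate) | CC(=O)CC(=O)OC(C)(C)C | starting material
9 | tert-butyl 5-{2,4-bis(tert-butyldimethylsilyloxy)-6-[(tert-butyldimethylsilyloxy)methyl]-3-methoxyphenyl}-3-oxopentanoate | CC(C)(C)OC(=O)CC(=O)CCc1c(CO[Si](C)(C)C(C)(C)C)cc(O[Si](C)(C)C(C)(C)C)c(OC)c1O[Si](C)(C)C(C)(C)C | intermediate
10 | tert-butyl (4Z)-5-{2,4-bis(tert-butyldimethylsilyloxy)-6-[(tert-butyldimethylsilyloxy)methyl]-3-methoxyphenyl}-4-(hydroxymethylidene)-3-oxopentanoate (enol form of the 4-formyl ester) | CC(C)(C)OC(=O)CC(=O)/C(Cc1c(CO[Si](C)(C)C(C)(C)C)cc(O[Si](C)(C)C(C)(C)C)c(OC)c1O[Si](C)(C)C(C)(C)C)=C\O | intermediate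
11 | 5-{2,4-bis(tert-butyldimethylsilyloxy)-6-[(tert-butyldimethylsilyloxy)methyl]-3-methoxybenzyl}-4-hydroxy-2H-pyran-2-one | O=C1C=C(O)C(Cc2c(CO[Si](C)(C)C(C)(C)C)cc(O[Si](C)(C)C(C)(C)C)c(OC)c2O[Si](C)(C)C(C)(C)C)=CO1 | intermediate
12 | 3-bromo-5-{2,4-bis(tert-butyldimethylsilyloxy)-6-[(tert-butyldimethylsilyloxy)methyl]-3-methoxybenzyl}-4-hydroxy-2H-pyran-2-one | O=C1OC=C(Cc2c(CO[Si](C)(C)C(C)(C)C)cc(O[Si](C)(C)C(C)(C)C)c(OC)c2O[Si](C)(C)C(C)(C)C)C(O)=C1Br | intermediate
13 | 3-bromo-5-{2,4-bis(tert-butyldimethylsilyloxy)-6-[(tert-butyldimethylsilyloxy)methyl]-3-methoxybenzyl}-2-oxo-2H-pyran-4-yl trifluoromethanesulfonate | O=C1OC=C(Cc2c(CO[Si](C)(C)C(C)(C)C)cc(O[Si](C)(C)C(C)(C)C)c(OC)c2O[Si](C)(C)C(C)(C)C)C(OS(=O)(=O)C(F)(F)F)=C1Br | intermediate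
14 | 3,4-dibromo-5-{2,4-bis(tert-butyldimethylsilyloxy)-6-[(tert-butyldimethylsilyloxy)methyl]-3-methoxybenzyl}-2H-pyran-2-one | O=C1OC=C(Cc2c(CO[Si](C)(C)C(C)(C)C)cc(O[Si](C)(C)C(C)(C)C)c(OC)c2O[Si](C)(C)C(C)(C)C)C(Br)=C1Br | intermediate
15 | tris(trimethylsilyloxy)ethene | C[Si](C)(C)OC=C(O[Si](C)(C)C)O[Si](C)(C)C | starting material
16 | 4,5-dibromo-6-{2,4-bis(tert-butyldimethylsilyloxy)-6-[(tert-butyldimethylsilyloxy)methyl]-3-methoxybenzyl}-7,8,8-tris(trimethylsilyloxy)-2-oxabicyclo[2.2.2]oct-5-en-3-one (racemic mixture of stereoisomers, transient) | O=C1OC2C(Cc3c(CO[Si](C)(C)C(C)(C)C)cc(O[Si](C)(C)C(C)(C)C)c(OC)c3O[Si](C)(C)C(C)(C)C)=C(Br)C1(Br)C(O[Si](C)(C)C)(O[Si](C)(C)C)C2O[Si](C)(C)C | intermediate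
17 | 1,2-dibromo-3-{2,4-bis(tert-butyldimethylsilyloxy)-6-[(tert-butyldimethylsilyloxy)methyl]-3-methoxybenzyl}-5,6,6-tris(trimethylsilyloxy)cyclohexa-1,3-diene (racemic, transient) | BrC1=C(Br)C(Cc2c(CO[Si](C)(C)C(C)(C)C)cc(O[Si](C)(C)C(C)(C)C)c(OC)c2O[Si](C)(C)C(C)(C)C)=CC(O[Si](C)(C)C)C1(O[Si](C)(C)C)O[Si](C)(C)C | intermediate
18 | 3,4-dibromo-5-{2,4-bis(tert-butyldimethylsilyloxy)-6-[(tert-butyldimethylsilyloxy)methyl]-3-methoxybenzyl}-1,2-bis(trimethylsilyloxy)benzene (fully silylated target) | COc1c(O[Si](C)(C)C(C)(C)C)cc(CO[Si](C)(C)C(C)(C)C)c(Cc2cc(O[Si](C)(C)C)c(O[Si](C)(C)C)c(Br)c2Br)c1O[Si](C)(C)C(C)(C)C | intermediate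
19 | 4-(2,3-dibromo-4,5-dihydroxybenzyl)-5-(hydroxymethyl)-2-methoxybenzene-1,3-diol (achiral) | COc1c(O)cc(CO)c(Cc2cc(O)c(O)c(Br)c2Br)c1O | target

**Total step count:** 12. **Longest linear sequence:** 12 steps (1 → 19).

**Steps most likely to fail**

1. Step 11. The silyl ketene acetal may add at C4 and expel bromide, or add in conjugate fashion with silyl transfer and lactone opening, instead of closing the second bond; the dihydroarene may also lose silanol incompletely. The fallback assembles the diarylmethane with ring B already intact. Setting out from 1 (used in excess), acid-promoted Friedel–Crafts benzylation (BF3·OEt2, dioxane, rt) with purchased 2,3-dibromo-4,5-dihydroxybenzyl alcohol (OCc1cc(O)c(O)c(Br)c1Br) should occur at C2 of 1, the only type of free position, ortho to one hydroxyl and para to the other. The para-hydroxyl of the benzyl alcohol stabilises the benzylic cation. This should give methyl 2-(2,3-dibromo-4,5-dihydroxybenzyl)-3,5-dihydroxy-4-methoxybenzoate F1. Reduction of its ester with excess DIBAL-H (THF, 0 °C → rt), to which aryl bromides are inert, would come back to the route at 19.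

2. Step 7. The dianion may be quenched by proton transfer from the more acidic formylated product or be formylated on oxygen, and deformylation may outrun the thermal loss of tert-butanol. The fallback builds the pyrone from the other side, by C-acylation of an aldehyde enol ether. Setting out from 7, alkylation of the lithium enolate of ethyl acetate (LDA, THF/DMPU, −78 °C) should give ethyl 3-{2,4-bis(tert-butyldimethylsilyloxy)-6-[(tert-butyldimethylsilyloxy)methyl]-3-methoxyphenyl}propanoate F2. DIBAL-H at −78 °C should give 3-{2,4-bis(tert-butyldimethylsilyloxy)-6-[(tert-butyldimethylsilyloxy)methyl]-3-methoxyphenyl}propanal F3. TMSCl/Et3N/NaI in MeCN should give its trimethylsilyl enol ether, 1-(trimethylsilyloxy)-3-{2,4-bis(tert-butyldimethylsilyloxy)-6-[(tert-butyldimethylsilyloxy)methyl]-3-methoxyphenyl}prop-1-ene F4 (E/Z mixture, both converge). Malonyl dichloride (Et2O, −78 °C → rt) acylates the enol ether at carbon and then closes the lactone on the aldehyde enol oxygen, which would come back to the route at 11.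

3. Step 1. Electrophilic attack at C2, which is flanked by the ester, may be slow, and the phenols may consume the chloroiminium reagent by O-formylation so that conversion stalls. The fallback introduces the carbon at the alcohol oxidation level by acid-mediated hydroxymethylation–lactonisation. Setting out from 1, paraformaldehyde (1.1 equiv) in conc. HCl/AcOH at 60 °C should give 4,6-dihydroxy-5-methoxyisobenzofuran-1(3H)-one F5, the ortho ester trapping the benzylic alcohol as the lactone. TBSCl/imidazole (DMF) should give 4,6-bis(tert-butyldimethylsilyloxy)-5-methoxyisobenzofuran-1(3H)-one F6, and reduction of the lactone with DIBAL-H would come back to the route at 5.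

**Further compounds**

F1 | step 11 | methyl 2-(2,3-dibromo-4,5-dihydroxybenzyl)-3,5-dihydroxy-4-methoxybenzoate | COC(=O)c1cc(O)c(OC)c(O)c1Cc1cc(O)c(O)c(Br)c1Br
F2 | step 7 | ethyl 3-{2,4-bis(tert-butyldimethylsilyloxy)-6-[(tert-butyldimethylsilyloxy)methyl]-3-methoxyphenyl}propanoate | CCOC(=O)CCc1c(CO[Si](C)(C)C(C)(C)C)cc(O[Si](C)(C)C(C)(C)C)c(OC)c1O[Si](C)(C)C(C)(C)C
F3 | step 7 | 3-{2,4-bis(tert-butyldimethylsilyloxy)-6-[(tert-butyldimethylsilyloxy)methyl]-3-methoxyphenyl}propanal | O=CCCc1c(CO[Si](C)(C)C(C)(C)C)cc(O[Si](C)(C)C(C)(C)C)c(OC)c1O[Si](C)(C)C(C)(C)C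
F4 | step 7 | 1-(trimethylsilyloxy)-3-{2,4-bis(tert-butyldimethylsilyloxy)-6-[(tert-butyldimethylsilyloxy)methyl]-3-methoxyphenyl}prop-1-ene (Z isomer drawn; E/Z mixture) | C[Si](C)(C)O/C=C\Cc1c(CO[Si](C)(C)C(C)(C)C)cc(O[Si](C)(C)C(C)(C)C)c(OC)c1O[Si](C)(C)C(C)(C)C
F5 | step 1 | 4,6-dihydroxy-5-methoxyisobenzofuran-1(3H)-one | O=C1OCc2c1cc(O)c(OC)c2O
F6 | step 1 | 4,6-bis(tert-butyldimethylsilyloxy)-5-methoxyisobenzofuran-1(3H)-one | O=C1OCc2c1cc(O[Si](C)(C)C(C)(C)C)c(OC)c2O[Si](C)(C)C(C)(C)C
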